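**Plan**
- Last cuts: the two benzyl ethers (hydrogenolysis), then C3–OH and C2–H, which go back to the C2=C3 enol ether of a flav-2-ene (4H-chromene).
- Key cut: ring C is opened at C4–C3 and at O1–C8a, a [3+3] union of an aryl methyl ketone enolate (O1–C2=C3) with a 2-bromobenzyl bromide (C4–C4a–C8a of ring A).
- Enabling feature: on ring A, C8a is ortho to the benzylic C4, and O1–C2(aryl)–C3 is the O–C=C of the enolate of a syringyl methyl ketone; its (Z) geometry holds O1 cis to C4.
- Forward order: ring A piece (lithiation/formylation/reduction of 3,5-dibromoanisole, B-alkyl Suzuki–Miyaura coupling that joins the bibenzyl chain, bromide); ketone piece (benzylated acetosyringone); ring C in the domino step.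
- Stereochemistry: both centres come from one asymmetric hydroboration of the C2=C3 bond; syn addition of H and B gives 2,3-trans, the isopinocampheyl group gives 2R,3S.

Key step: step 6

Assumption: the facial sense of step 7 is taken from the behaviour of 1-arylcycloalkenes toward IpcBH2 (O1 in place of a ring CH2); IpcBH2 from (−)-α-pinene would be used if a model compound showed the opposite sense.

**Step 1**
Reactants: 1 3-(benzyloxy)benzaldehyde
Product: 2 1-(benzyloxy)-3-ethenylbenzene
Conditions: Ph3PCH3Br, KOtBu, THF, 0 °C to rt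
Reagents that add atoms: methyltriphenylphosphonium bromide, C[P+](c1ccccc1)(c1ccccc1)c1ccccc1.[Br-]
Why: Wittig methylenation of an aromatic aldehyde with the non-stabilised ylide is reliable and leaves the benzyl ether untouched; no stereocentre is formed.

**Step 2**
Reactants: 3 1,3-dibromo-5-methoxybenzene
Product: 6 (2,6-dibromo-4-methoxyphenyl)methanol, via (2,6-dibromo-4-methoxyphenyl)lithium 4 (not isolated), via 2,6-dibromo-4-methoxybenzaldehyde 5 (not isolated)
Conditions: LiN(iPr)2 (1.05 equiv), THF, −78 °C; DMF, −78 to −20 °C; then MeOH, NaBH4, 0 °C; aqueous work-up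
Reagents that add atoms: N,N-dimethylformamide, CN(C)C=O
Why: LiN(iPr)2 should remove the most acidic ring proton, the one flanked by both bromine atoms (halogen-directed ortho-lithiation, kept at −78 °C so that no aryne forms), and formylation with DMF followed by NaBH4 reduction in the same flask should give the benzylic alcohol; no stereocentre is formed.

**Step 3**
Reactants: 2 1-(benzyloxy)-3-ethenylbenzene; 6 (2,6-dibromo-4-methoxyphenyl)methanol
Product: 8 (2-{2-[3-(benzyloxy)phenyl]ethyl}-6-bromo-4-methoxyphenyl)methanol, via B-alkyl-9-BBN 7 (not isolated)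
Conditions: 2, 9-BBN (0.5 M in THF), 0 °C to rt; then 6 (2 equiv), PdCl2(dppf) (3 mol %), aq. K3PO4, DMF/THF, 60 °C
Reagents that add atoms: none
Why: 9-BBN adds anti-Markovnikov to the styrene and the B-alkyl-9-BBN should undergo B-alkyl Suzuki–Miyaura coupling at one of the two equivalent C–Br bonds of 6, which is used in excess so that mono-coupling dominates (the product has lost one electron-withdrawing bromine and should add oxidatively to zerovalent palladium more slowly); no stereocentre is formed.

**Step 4**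
Reactants: 8 (2-{2-[3-(benzyloxy)phenyl]ethyl}-6-bromo-4-methoxyphenyl)methanol
Product: 9 1-{2-[3-(benzyloxy)phenyl]ethyl}-3-bromo-2-(bromomethyl)-5-methoxybenzene
Conditions: CBr4, PPh3, CH2Cl2, 0 °C; used crude
Reagents that add atoms: carbon tetrabromide, BrC(Br)(Br)Br
Why: The Appel reaction converts the electron-rich benzylic alcohol into the bromide under neutral conditions that spare the aryl bromide and the benzyl and methyl ethers.

**Step 5**
Reactants: 10 1-(4-hydroxy-3,5-dimethoxyphenyl)ethan-1-one (acetosyringone)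
Product: 11 1-[4-(benzyloxy)-3,5-dimethoxyphenyl]ethan-1-one
Conditions: BnBr, K2CO3, DMF, 60 °C
Reagents that add atoms: benzyl bromide, BrCc1ccccc1
Why: Williamson ether synthesis on the acidic phenol masks it for the enolate chemistry with a group that the final hydrogenolysis removes together with the other benzyl ether.

**Step 6**
Reactants: 11 1-[4-(benzyloxy)-3,5-dimethoxyphenyl]ethan-1-one; 9 1-{2-[3-(benzyloxy)phenyl]ethyl}-3-bromo-2-(bromomethyl)-5-methoxybenzene
Product: 14 2-[4-(benzyloxy)-3,5-dimethoxyphenyl]-5-{2-[3-(benzyloxy)phenyl]ethyl}-7-methoxy-4H-chromene, via lithium enolate 12 (not isolated), via bromo ketone 13 (not isolated)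
Conditions: 11 (1.5 equiv), LiN(SiMe3)2 (1.5 equiv), THF, −78 °C; 9 (1.0 equiv), −78 to 0 °C; then NaOtBu (1.5 equiv), CuI (10 mol %), 1,10-phenanthroline (20 mol %), toluene, 100 °C, sealed vessel; chromatography on Et3N-deactivated silica
Reagents that add atoms: none
Why: The lithium enolate 12 attacks the benzylic C–Br bond of 9 in an SN2 alkylation, which forms C4–C3 and gives ketone 13; NaOtBu then regenerates the enolate, whose (Z) geometry (aryl and C4 trans across C2=C3 to avoid allylic strain) places O1 on the same side as C4 and within reach of C8a. A phenanthroline-ligated cuprous enolate adds oxidatively to the C8a–Br bond, and reductive elimination from the trivalent copper intermediate forms O1–C8a (Ullmann-type enolate O-arylation). The closest known reaction types are the benzylation of aryl methyl ketone enolates, the copper-catalysed domino C-benzylation/O-arylation of 1,3-dicarbonyl compounds with 2-bromobenzyl bromides to 4H-chromenes, and the intramolecular O-arylation of simple ketone enolates to benzofurans. Ring C closes in a 6-exo mode through oxygen, since closure through C3 would need a four-membered ring. No stereocentre is formed; the step delivers the C2=C3 enol ether on which step 7 sets both. The selectivities needed are C- over O-alkylation and mono- over dialkylation (lithium counter-ion in THF at low temperature, enolate in excess) and discrimination of the two C–Br bonds of 9 (the sp3 bond reacts without catalyst at −78 °C, the sp2 bond only under copper catalysis).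

**Step 7**
Reactants: 14 2-[4-(benzyloxy)-3,5-dimethoxyphenyl]-5-{2-[3-(benzyloxy)phenyl]ethyl}-7-methoxy-4H-chromene
Product: 16 (2R,3S)-2-[4-(benzyloxy)-3,5-dimethoxyphenyl]-5-{2-[3-(benzyloxy)phenyl]ethyl}-7-methoxy-3,4-dihydro-2H-chromen-3-ol, via flavan-3-yl(isopinocampheyl)borane 15 (not isolated)
Conditions: IpcBH2 (from (+)-α-pinene, 1.5 equiv, stock solution), THF, −25 to 0 °C; then 3 M NaOH, 30% H2O2, 0 °C to rt
Reagents that add atoms: hydrogen peroxide, OO
Why: In this asymmetric hydroboration with a chiral monoalkylborane, boron should add to C3 (β to the enol-ether oxygen and remote from the aryl-bearing C2) and hydrogen to C2 on the same face, so that oxidation with retention gives the 2,3-trans relationship, while the isopinocampheyl group from (+)-α-pinene should select the face that leads to 2R,3S, as it does for 1-arylcycloalkenes.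

**Step 8**
Reactants: 16 (2R,3S)-2-[4-(benzyloxy)-3,5-dimethoxyphenyl]-5-{2-[3-(benzyloxy)phenyl]ethyl}-7-methoxy-3,4-dihydro-2H-chromen-3-ol
Product: 17 (2R,3S)-2-(4-hydroxy-3,5-dimethoxyphenyl)-5-[2-(3-hydroxyphenyl)ethyl]-7-methoxy-3,4-dihydro-2H-chromen-3-ol (CNP0118545.1)
Conditions: H2 (1 atm), Pd(OH)2/C, THF/MeOH, rt
Reagents that add atoms: none
Why: Hydrogenolysis of the two benzyl aryl ethers under neutral conditions at room temperature should free both phenols without cleaving the cyclic benzylic C2–O1 bond or disturbing C2 and C3, as is usual for benzyl-protected flavan-3-ols.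

**Compound list**
1 | 3-(benzyloxy)benzaldehyde | O=Cc1cccc(OCc2ccccc2)c1 | starting material
2 | 1-(benzyloxy)-3-ethenylbenzene | C=Cc1cccc(OCc2ccccc2)c1 | intermediate
3 | 1,3-dibromo-5-methoxybenzene | COc1cc(Br)cc(Br)c1 | starting material
4 | (2,6-dibromo-4-methoxyphenyl)lithium | [Li]c1c(Br)cc(OC)cc1Br | intermediate
5 | 2,6-dibromo-4-methoxybenzaldehyde | COc1cc(Br)c(C=O)c(Br)c1 | intermediate
6 | (2,6-dibromo-4-methoxyphenyl)methanol | COc1cc(Br)c(CO)c(Br)c1 | intermediate
7 | 9-{2-[3-(benzyloxy)phenyl]ethyl}-9-borabicyclo[3.3.1]nonane | C(Cc1cccc(OCc2ccccc2)c1)B1C2CCCC1CCC2 | intermediate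
8 | (2-{2-[3-(benzyloxy)phenyl]ethyl}-6-bromo-4-methoxyphenyl)methanol | COc1cc(Br)c(CO)c(CCc2cccc(OCc3ccccc3)c2)c1 | intermediate
9 | 1-{2-[3-(benzyloxy)phenyl]ethyl}-3-bromo-2-(bromomethyl)-5-methoxybenzene | COc1cc(Br)c(CBr)c(CCc2cccc(OCc3ccccc3)c2)c1 | intermediate
10 | 1-(4-hydroxy-3,5-dimethoxyphenyl)ethan-1-one (acetosyringone) | CC(=O)c1cc(OC)c(O)c(OC)c1 | starting material
11 | 1-[4-(benzyloxy)-3,5-dimethoxyphenyl]ethan-1-one | CC(=O)c1cc(OC)c(OCc2ccccc2)c(OC)c1 | intermediate
12 | lithium 1-[4-(benzyloxy)-3,5-dimethoxyphenyl]ethen-1-olate | C=C(O[Li])c1cc(OC)c(OCc2ccccc2)c(OC)c1 | intermediate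
13 | 1-[4-(benzyloxy)-3,5-dimethoxyphenyl]-3-(2-{2-[3-(benzyloxy)phenyl]ethyl}-6-bromo-4-methoxyphenyl)propan-1-one | COc1cc(Br)c(CCC(=O)c2cc(OC)c(OCc3ccccc3)c(OC)c2)c(CCc2cccc(OCc3ccccc3)c2)c1 | intermediate
14 | 2-[4-(benzyloxy)-3,5-dimethoxyphenyl]-5-{2-[3-(benzyloxy)phenyl]ethyl}-7-methoxy-4H-chromene | COc1cc(CCc2cccc(OCc3ccccc3)c2)c2c(c1)OC(c1cc(OC)c(OCc3ccccc3)c(OC)c1)=CC2 | intermediate
15 | {2-[4-(benzyloxy)-3,5-dimethoxyphenyl]-5-{2-[3-(benzyloxy)phenyl]ethyl}-7-methoxy-3,4-dihydro-2H-chromen-3-yl}(isopinocampheyl)borane, boron on C3 trans to the 2-aryl group, spatial arrangement as in 16 | COc1cc(CCc2cccc(OCc3ccccc3)c2)c2c(c1)O[C@H](c1cc(OC)c(OCc3ccccc3)c(OC)c1)[C@@H](B[C@@H]1C[C@@H]3C[C@H]([C@H]1C)C3(C)C)C2 | intermediate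
16 | (2R,3S)-2-[4-(benzyloxy)-3,5-dimethoxyphenyl]-5-{2-[3-(benzyloxy)phenyl]ethyl}-7-methoxy-3,4-dihydro-2H-chromen-3-ol | COc1cc(CCc2cccc(OCc3ccccc3)c2)c2c(c1)O[C@H](c1cc(OC)c(OCc3ccccc3)c(OC)c1)[C@@H](O)C2 | intermediate
17 | (2R,3S)-2-(4-hydroxy-3,5-dimethoxyphenyl)-5-[2-(3-hydroxyphenyl)ethyl]-7-methoxy-3,4-dihydro-2H-chromen-3-ol | COc1cc(CCc2cccc(O)c2)c2c(c1)O[C@H](c1cc(OC)c(O)c(OC)c1)[C@@H](O)C2 | target

**Totals**
Total step count: 8. Longest linear sequence: 6 steps (steps 2, 3, 4, 6, 7, 8, from 3 to 17).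

**Steps most likely to fail**

Step 6. The product ketone may exchange a proton with unreacted enolate and be benzylated a second time, or the copper-mediated C–O bond formation may stall on the electron-rich, ortho-substituted aryl bromide, with protodebromination or intermolecular coupling instead. The fallback sets out from 8 and 11 and comes back at 14; it makes C4–C3 as a C=C bond, so that over-alkylation cannot occur. Alcohol 8 is oxidised with MnO2 (CH2Cl2, rt) to 2-{2-[3-(benzyloxy)phenyl]ethyl}-6-bromo-4-methoxybenzaldehyde F1. Claisen–Schmidt condensation of F1 with ketone 11 (KOH, EtOH, rt) gives (2E)-1-[4-(benzyloxy)-3,5-dimethoxyphenyl]-3-(2-{2-[3-(benzyloxy)phenyl]ethyl}-6-bromo-4-methoxyphenyl)prop-2-en-1-one F2. Conjugate reduction with catalytic [(Ph3P)CuH]6 and polymethylhydrosiloxane (toluene, rt, then aqueous work-up) gives ketone 13, now isolated and purified. A separate ring closure under palladium catalysis (Pd2(dba)3, DPEphos, Cs2CO3, toluene, 100 °C) then gives 14.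

Step 7. Facial selectivity may be poor on this benzo-fused enol ether, or the β-aryloxy organoborane may eliminate and open ring C. The fallback sets out from 14 and comes back at 16. Hydroboration with BH3·SMe2 (THF, 0 °C) and oxidation (NaOH, H2O2) gives racemic trans-2-[4-(benzyloxy)-3,5-dimethoxyphenyl]-5-{2-[3-(benzyloxy)phenyl]ethyl}-7-methoxy-3,4-dihydro-2H-chromen-3-ol F3. It is resolved by a lipase (Burkholderia cepacia lipase or Candida antarctica lipase B, vinyl acetate, MTBE, 35 °C). By analogy with trans-2-arylcycloalkanols the enzyme should acylate the (2S,3R) enantiomer to (2S,3R)-2-[4-(benzyloxy)-3,5-dimethoxyphenyl]-5-{2-[3-(benzyloxy)phenyl]ethyl}-7-methoxy-3,4-dihydro-2H-chromen-3-yl acetate F4 and leave alcohol 16, which is separated by chromatography.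

Step 3. The two equivalent C–Br bonds of 6 may not be told apart well enough, so that double coupling erodes the yield. The fallback sets out from 6 and comes back at 8; it replaces the statistical differentiation by a chemoselective one. Treatment of 6 with n-BuLi (2.1 equiv, THF, −78 °C; alkoxide formation, then a single bromine–lithium exchange) and quenching with I2 gives (2-bromo-6-iodo-4-methoxyphenyl)methanol F5. Borane 7 is then coupled at room temperature (PdCl2(dppf), aq. K3PO4, DMF/THF), where the C–I bond should react and the C–Br bond remain, to give 8.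

**Further compounds**
F1 | step 6 | 2-{2-[3-(benzyloxy)phenyl]ethyl}-6-bromo-4-methoxybenzaldehyde | COc1cc(Br)c(C=O)c(CCc2cccc(OCc3ccccc3)c2)c1
F2 | step 6 | (2E)-1-[4-(benzyloxy)-3,5-dimethoxyphenyl]-3-(2-{2-[3-(benzyloxy)phenyl]ethyl}-6-bromo-4-methoxyphenyl)prop-2-en-1-one | COc1cc(Br)c(/C=C/C(=O)c2cc(OC)c(OCc3ccccc3)c(OC)c2)c(CCc2cccc(OCc3ccccc3)c2)c1
F3 | step 7 | racemic trans-2-[4-(benzyloxy)-3,5-dimethoxyphenyl]-5-{2-[3-(benzyloxy)phenyl]ethyl}-7-methoxy-3,4-dihydro-2H-chromen-3-ol (both enantiomers) | COc1cc(CCc2cccc(OCc3ccccc3)c2)c2c(c1)O[C@H](c1cc(OC)c(OCc3ccccc3)c(OC)c1)[C@@H](O)C2.COc1cc(CCc2cccc(OCc3ccccc3)c2)c2c(c1)O[C@@H](c1cc(OC)c(OCc3ccccc3)c(OC)c1)[C@H](O)C2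
F4 | step 7 | (2S,3R)-2-[4-(benzyloxy)-3,5-dimethoxyphenyl]-5-{2-[3-(benzyloxy)phenyl]ethyl}-7-methoxy-3,4-dihydro-2H-chromen-3-yl acetate | COc1cc(CCc2cccc(OCc3ccccc3)c2)c2c(c1)O[C@@H](c1cc(OC)c(OCc3ccccc3)c(OC)c1)[C@H](OC(C)=O)C2
F5 | step 3 | (2-bromo-6-iodo-4-methoxyphenyl)methanol | COc1cc(Br)c(CO)c(I)c1
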